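Readings and results are simulated from invented constants.

**The choice.** If you want more product at 2.0 h from your next flask, settle its temperature first, and let one ratio guide you.

the same everywhere: starting material 0.050 M
- theta: partner 0.030 M (fed, over 15 min); temperature 8 °C; run made earlier
- eta: partner 0.11 M (fed, over 15 min); temperature 24 °C; run made earlier
- alder: partner 0.0800 M (fed, over 15 min); temperature 0 °C; time 2.0 h
- maple: partner 0.0250 M (fed, over 15 min); temperature 30 °C; time 2.0 h
- oak: partner 0.0250 M (fed, over 15 min); temperature 0 °C; time 2.0 h
- elm: partner 0.0800 M (fed, over 15 min); temperature 30 °C; time 2.0 h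

| run | time / min | product / % | starting material / % |
|---|---|---|---|
| theta | 10.0 | 0 | 95.1 |
| theta | 15.0 | 1.6 | 86.1 |
| theta | 25.0 | 2.6 | 71.1 |
| theta | 40.0 | 10.3 | 55.7 |
| theta | 80.0 | 24.8 | 33.4 |
| theta | 120 | 31.2 | 19.7 |
| eta | 3.00 | 0.1 | 91.7 |
| eta | 5.00 | 3.4 | 80.5 |
| eta | 8.00 | 7.5 | 58.4 |
| eta | 12.0 | 13.4 | 33.4 |
| eta | 25.0 | 9.1 | 6.4 |
| eta | 40.0 | 7.3 | 1.3 |

(readings scatter by 1 percentage point)

- the flasks by amount of product, in percent of the starting material charged, highest first, at 2.0 h (alder / maple / oak / elm)
- the amount of product, in percent of the starting material charged of the flask you put first, at 2.0 h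
- the amount of product, in percent of the starting material charged of the flask you put last, at 2.0 h

- a reading or a percentage of product counts all its forms, free or not
- a reading of starting material is of its free form alone

**Product share.** Set the product read against the starting material lost at the same moment. Time does not drop out of this ratio while a flask moves: eta's falls from 20.1% at 12.0 min to 9.72% at 25.0 min. Eta's last reading, with nearly all its starting material lost, gives 7.40%: this is its product share, the product standing per starting material lost at that moment, which you may know as selectivity. Theta's last reading gives 38.9%, after 23.3% at 40.0 min and 37.2% at 80.0 min, so theta's share is rising where eta's falls. But theta still held 19.7% starting material, and both readings carry a scatter of 1 percentage point, so this share is rough.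

**My reckoning.** Eta's share, read at 40.0 min and 24 °C, is 5.26 times smaller than theta's, read at 120 min and 8 °C, though the two runs differ in partner and in the moment as well. As a rough assumption of my own, I put the whole fall on temperature and take the same fall per degree beyond that range. Elm has c(partner) of 0.0800 M, more than its c(starting material) of 0.050 M, and it is hotter than eta, so I expect its starting material to go as eta's did. Its product is then simply its share, 3.97%, and I put it last. Maple and oak, with c(partner) at half of c(starting material), may keep starting material, so I apply no share to them. Alder is cold with partner in excess, so I put it first, below theta's share. Charge alder next and leave elm out.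

**The result.** The forecast, holding that “excess partner and heat destroy it”, gave alder > maple > oak > elm, with 27% and 3%. The simulation gives alder > oak > maple > elm, with 28.7% and 4.39%.

    intermediate ⇌ product (K = 0.850, k = 0.00600 min⁻¹, Ea = 95.0 kJ mol⁻¹, ΔH = −67.0 kJ mol⁻¹)
    starting material + product ⇌ idle adduct, settled at all times (K = 920 M⁻¹, ΔH = −39.0 kJ mol⁻¹)
    starting material + partner → intermediate (k = 0.380 M⁻¹ min⁻¹, Ea = 50.0 kJ mol⁻¹)
    (constants at 0 °C)

**Come to rest?** Elm has stopped: it holds 0.00628% starting material, its share is 4.39% against my 3.97%, and ten times the time leaves its product at 4.39%. Its repeat at 15 °C shows, at 2.00 h, a share of 19.9%, where the same reckoning gives 18.8%. Maple also stands still, at 8.75% product and again 8.75% at 20.0 h. Oak is still moving, from 13.5% to 42.7% at that time, and alder climbs from 28.7% to 46.4%.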